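Ring B of this guai-4-en-3-one (guaiane numbering) is cut on both sides of its oxygenated C7–C8 edge, at C6–C7 and C8–C9. The ten carbons left (ring A, C15, C6, C9, C10, C14) are the thujane skeleton, with C6 as the cyclopropane methylene. The edge is a five-carbon alkyne. One rhodium-catalysed intermolecular [5+2] cycloaddition of a 1-isopropenylbicyclo[3.1.0]hexane (ketal of dehydro-α-thujone) and 2-methylbut-3-yn-2-ol spends the C1–C6 cyclopropane bond, which is absent from the target. It closes ring B and assembles all fifteen skeletal carbons. The surviving C5 stereocentre then directs hydroboration of C7=C8. A final base-mediated alkene walk erases C4 and C5 while setting C1 and C10.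

Key step: step 4

Remark: guaiane numbering is used for every compound. Ring A is C1–C5 (C15 on C4), ring B is C1, C5–C10 (C14 on C10), and the side chain C11–C13 sits on C7. In 1–4 the cyclopropane is C1/C5/C6 and the three-carbon group on C1 is C10 with C9 and C14. β is the face that carries H5 and C15 in 1.
Remark: C4 and C5 are erased in step 8, so any epimerisation at C4 on the way is without consequence. Structures show the α-thujone configuration.

Step 1
Reactants: 1 (−)-α-thujone
Product: 2 (1R,4R,5R)-1-(2-hydroxypropan-2-yl)-4-methylbicyclo[3.1.0]hexan-3-one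
Conditions: methyl(trifluoromethyl)dioxirane (1.2 equiv), CH2Cl2/CF3COCH3, −20 °C
Reagents that add atoms: methyl(trifluoromethyl)dioxirane, CC1(OO1)C(F)(F)F
Why: Dioxirane C–H hydroxylation (concerted oxygen insertion) should pick the isopropyl methine C10–H, the only unhindered tertiary C–H and one activated by hyperconjugation with the adjacent cyclopropane, whereas C4–H is deactivated by the carbonyl group and C5–H is a strong cyclopropane C–H; no stereocentre is formed or touched.

Step 2
Reactants: 2 (1R,4R,5R)-1-(2-hydroxypropan-2-yl)-4-methylbicyclo[3.1.0]hexan-3-one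
Product: 3 dehydro-α-thujone, (1R,4R,5R)-4-methyl-1-(prop-1-en-2-yl)bicyclo[3.1.0]hexan-3-one
Conditions: Burgess reagent, toluene, 50 °C
Reagents that add atoms: none
Why: Burgess dehydration (syn elimination of a sulfamate ester under neutral, nucleophile-free conditions) can only remove a methyl hydrogen because C1 is quaternary, so the isopropenyl group is the sole possible alkene, and the absence of halide avoids homoallylic opening of the cyclopropylcarbinyl system.

Step 3
Reactants: 3 dehydro-α-thujone
Product: 4 (1R,4R,5R)-4-methyl-1-(prop-1-en-2-yl)spiro[bicyclo[3.1.0]hexane-3,2'-[1,3]dioxolane]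
Conditions: HOCH2CH2OH, PPTS (cat.), benzene, reflux, Dean–Stark
Reagents that add atoms: ethylene glycol, OCCO
Why: Acid-catalysed ketalisation with azeotropic removal of water masks the C3 ketone against borane in step 5, and PPTS is too weak an acid to ionise the isopropenylcyclopropane.

Step 4
Reactants: 4 (1R,4R,5R)-4-methyl-1-(prop-1-en-2-yl)spiro[bicyclo[3.1.0]hexane-3,2'-[1,3]dioxolane]; 5 2-methylbut-3-yn-2-ol
Product: 6 (4R,5R)-3,3-ethylenedioxyguaia-1(10),7-dien-11-ol (H5 β, C15 β)
Conditions: [Rh(CO)2Cl]2 (5 mol %), 5 (2 equiv, slow addition), ClCH2CH2Cl, 80 °C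
Reagents that add atoms: none
Why: Monovalent rhodium binds the isopropenyl group of 4 and inserts into the adjacent cyclopropane bond C1–C6 to give a trivalent (σ-alkyl)(π-allyl)rhodacyclohexene, alkyne 5 then inserts at the allyl terminus C9 (bond C8–C9), and C(sp2)–C(sp3) reductive elimination from the eight-membered rhodacycle forges C6–C7. The closest known reaction type is the intermolecular rhodium-catalysed [5+2] cycloaddition of alkyl-substituted, heteroatom-free vinylcyclopropanes and terminal alkynes. Ring B is the only ring closed, and it closes as a cycloaddition by reductive elimination within a metallacycle, not by an endo or exo attack along an open chain, while the cyclopropane is the temporary ring that is spent. No new stereocentre is formed: C1 becomes sp2 (C1=C10), whereas C5, none of whose bonds is touched, keeps its configuration and carries the chirality of thujone into 6. Three selectivities are needed: cleavage of C1–C6 rather than the ring-fusion bond C1–C5 (C6 is the less substituted carbon and C1–C5 cleavage would lead to a bridgehead alkene in a bicyclo[4.3.1] frame), attachment of the carbinol-bearing alkyne carbon to C6 (the bulky CMe2OH group stays distal to the first C–C bond formed at C9), and cross-reaction rather than alkyne oligomerisation (slow addition of 5). The methyl group on C10 and the quaternary C1 favour the rotamer in which C9 lies over C6, which is what lets unactivated vinylcyclopropanes react intermolecularly.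

Step 5
Reactants: 6 (4R,5R)-3,3-ethylenedioxyguaia-1(10),7-dien-11-ol
Product: 8 (4R,5R,7S,8S)-3,3-ethylenedioxyguai-1(10)-ene-8,11-diol (H7 α, 8α-OH, trans to the side chain), via oxaborolane 7 (not isolated)
Conditions: BH3·SMe2 (2 equiv), THF, 0 °C to rt; then NaOH, H2O2, 0 °C
Reagents that add atoms: hydrogen peroxide, OO; borane–dimethyl sulfide, C[S+](C)[BH3-] (boron only in 7)
Why: Hydroboration–oxidation places boron on the less substituted C8 and hydrogen on C7 by syn addition from the convex α face, because the ring fusion locks the cyclohepta-1,4-diene of 6 in one twist form in which C5, its axial β-hydrogen and C1 cover the β face of C7=C8, so H7 becomes α (its final configuration) and oxidation with retention gives the 8α-hydroxyl, while the tetrasubstituted C1=C10 bond reacts more slowly and the ketal shields C3.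

Step 6
Reactants: 8 (4R,5R,7S,8S)-3,3-ethylenedioxyguai-1(10)-ene-8,11-diol
Product: 9 (4R,5R,7S,8R)-3,3-ethylenedioxy-11-hydroxyguai-1(10)-en-8-yl methacrylate (8β-ester, cis to the side chain)
Conditions: methacrylic acid, PPh3, DIAD, toluene, 0 °C to rt
Reagents that add atoms: methacrylic acid, C=C(C)C(=O)O
Why: In this Mitsunobu esterification the alkoxyphosphonium salt of the secondary 8α-alcohol is displaced by methacrylate in an SN2 process with inversion, which sets the 8β (R) configuration and installs the ester in the same operation, the tertiary C11 hydroxyl being inert.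

Step 7
Reactants: 9 (4R,5R,7S,8R)-3,3-ethylenedioxy-11-hydroxyguai-1(10)-en-8-yl methacrylate
Product: 10 (4R,5R,7S,8R)-11-acetoxy-3,3-ethylenedioxyguai-1(10)-en-8-yl methacrylate
Conditions: Ac2O, DMAP (cat.), pyridine, 50 °C
Reagents that add atoms: acetic anhydride, CC(=O)OC(C)=O
Why: DMAP-catalysed acylation (N-acetylpyridinium transfer) is strong enough for the hindered tertiary C11 alcohol and touches neither the ketal, the methacrylate nor any stereocentre.

Step 8
Reactants: 10 (4R,5R,7S,8R)-11-acetoxy-3,3-ethylenedioxyguai-1(10)-en-8-yl methacrylate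
Product: 14 (1R,7S,8R,10S)-11-acetoxy-3-oxoguai-4-en-8-yl methacrylate (target), via β,γ-enone 11 (not isolated), via 1(2)-enone 12 (not isolated), via 1(5)-enone 13 (not isolated)
Conditions: PPTS (cat.), acetone/H2O, 56 °C; evaporate; DBU, toluene, 80 °C
Reagents that add atoms: water, O
Why: Ketal hydrolysis frees the β,γ-unsaturated ketone 11, whose doubly activated C2–H lets DBU start a dienolate-mediated alkene walk of the prostaglandin A to B type (C1=C10 to C1=C2 to C1=C5 to C4=C5) that ends in the tetrasubstituted conjugated enone as thermodynamic sink, erases C4 and C5, and sets C10 and C1 by reversible γ-protonation under control of the fixed C7 and C8 centres, the 1βH,10β-methyl isomer being the one that places the C7 side chain, C14 and the C1–C2 bond all equatorial in a twist-chair of ring B whose C5–C1 torsion fits the flat cyclopentenone.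

Compound list
1 | (−)-α-thujone, (1S,4R,5R)-4-methyl-1-(propan-2-yl)bicyclo[3.1.0]hexan-3-one | C[C@@H]1[C@H]2C[C@]2(CC1=O)C(C)C | starting material
2 | (1R,4R,5R)-1-(2-hydroxypropan-2-yl)-4-methylbicyclo[3.1.0]hexan-3-one | C[C@@H]1[C@H]2C[C@]2(CC1=O)C(C)(C)O | intermediate
3 | dehydro-α-thujone, (1R,4R,5R)-4-methyl-1-(prop-1-en-2-yl)bicyclo[3.1.0]hexan-3-one | C[C@@H]1[C@H]2C[C@]2(CC1=O)C(C)=C | intermediate
4 | (1R,4R,5R)-4-methyl-1-(prop-1-en-2-yl)spiro[bicyclo[3.1.0]hexane-3,2'-[1,3]dioxolane] | C[C@@H]1[C@H]2C[C@]2(CC13OCCO3)C(C)=C | intermediate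
5 | 2-methylbut-3-yn-2-ol | C#CC(C)(C)O | starting material
6 | (4R,5R)-3,3-ethylenedioxyguaia-1(10),7-dien-11-ol | C[C@@H]1[C@H]2CC(C(C)(C)O)=CCC(C)=C2CC13OCCO3 | intermediate
7 | cyclic borinate of 6, a 1,2-oxaborolane (B–H) that spans C8 (α bond) and O11, H7 α | C[C@@H]1[C@H]2C[C@H]3[C@@H](BOC3(C)C)CC(C)=C2CC14OCCO4 | intermediate
8 | (4R,5R,7S,8S)-3,3-ethylenedioxyguai-1(10)-ene-8,11-diol | C[C@@H]1[C@H]2C[C@H](C(C)(C)O)[C@@H](O)CC(C)=C2CC13OCCO3 | intermediate
9 | (4R,5R,7S,8R)-3,3-ethylenedioxy-11-hydroxyguai-1(10)-en-8-yl methacrylate | C[C@@H]1[C@H]2C[C@H](C(C)(C)O)[C@H](OC(=O)C(C)=C)CC(C)=C2CC13OCCO3 | intermediate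
10 | (4R,5R,7S,8R)-11-acetoxy-3,3-ethylenedioxyguai-1(10)-en-8-yl methacrylate | C[C@@H]1[C@H]2C[C@H](C(C)(C)OC(C)=O)[C@H](OC(=O)C(C)=C)CC(C)=C2CC13OCCO3 | intermediate
11 | (4R,5R,7S,8R)-11-acetoxy-3-oxoguai-1(10)-en-8-yl methacrylate | C[C@@H]1[C@H]2C[C@H](C(C)(C)OC(C)=O)[C@H](OC(=O)C(C)=C)CC(C)=C2CC1=O | intermediate
12 | 11-acetoxy-3-oxoguai-1-en-8β-yl methacrylate (C1=C2, H5 β, H10 α, H7 α) | C[C@@H]1[C@H]2C[C@H](C(C)(C)OC(C)=O)[C@H](OC(=O)C(C)=C)C[C@H](C)C2=CC1=O | intermediate
13 | 11-acetoxy-3-oxoguai-1(5)-en-8β-yl methacrylate (H10 α, H7 α, C15 β) | C[C@@H]1C(C[C@H](C(C)(C)OC(C)=O)[C@H](OC(=O)C(C)=C)C[C@@H]2C)=C2CC1=O | intermediate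
14 | (1R,7S,8R,10S)-11-acetoxy-3-oxoguai-4-en-8-yl methacrylate | C=C(C)C(=O)O[C@@H]1C[C@H](C)[C@H]2CC(=O)C(C)=C2C[C@@H]1C(C)(C)OC(C)=O | target

Total step count: 8. Longest linear sequence: 8 steps (1 to 14).

Steps most likely to fail

Step 4. Opening of the fully alkyl-substituted vinylcyclopropane may be slow. β-Hydride elimination at C5 to ring-opened dienes, oligomerisation of the alkyne, catalyst binding by the free hydroxyl, or leakage of regiocontrol could then take over. The fallback sets out from 4. The cycloaddition is run with tert-butyl propiolate, an electron-poor alkyne without a free hydroxyl that inserts faster. Its bulk and Michael polarity both send the unsubstituted carbon to C9, which should give the C7 tert-butyl ester cycloadduct F1. Double addition of MeLi/CeCl3 (THF, −78 °C) then builds the carbinol after the ring instead of before it and comes back to the route at 6.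

Step 6. Displacement at a carbinol flanked by the quaternary side chain may be slow. Anti elimination towards C9 (conjugated diene) or participation of the homoallylic C1=C10 bond could compete with inversion. The fallback sets out from 8. Oxidation with Dess–Martin periodinane should give the β-hydroxy ketone F2. LiBH(s-Bu)3 (THF, −78 °C) attacks from the α face, anti to the β side chain, to give the cis-diol F3. Selective acylation of the secondary hydroxyl with methacrylic anhydride/DMAP comes back to the route at 9.

Step 8. Equilibration may be incomplete. The walk could stall at the 1(2)-enone or fix C10 under kinetic rather than thermodynamic control, with loss of selectivity at C1 and C10, and DBU could slowly attack the methacrylate. The fallback sets out from 8 and fixes C10 kinetically.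
- Hydroxyl-directed hydrogenation with [Ir(cod)(PCy3)(py)]PF6 (H2, CH2Cl2) lets the homoallylic 8α-hydroxyl deliver hydrogen to the α face of C1=C10. This gives the saturated diol F4 (H1 α, H10 α, C14 β).
- Mitsunobu esterification as in step 6 gives the methacrylate F5.
- Acetylation as in step 7 gives the diester ketal F6.
- Ketal hydrolysis gives the cyclopentanone F7.
- Dehydrogenation with IBX (DMSO, 70 °C) through the more substituted enol introduces C4=C5 and gives the 1-epi-enone F8.
- Brief treatment with DBU epimerises only the γ-position C1 to the trans 1βH,10β-methyl arrangement and comes back to the route at 14.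

Further compounds
F1 | step 4 | tert-butyl (4R,5R)-3,3-ethylenedioxy-12,13-dinorguaia-1(10),7-dien-11-oate (tert-butyl ester on C7) | C[C@@H]1[C@H]2CC(C(=O)OC(C)(C)C)=CCC(C)=C2CC13OCCO3
F2 | step 6 | (4R,5R,7R)-3,3-ethylenedioxy-11-hydroxyguai-1(10)-en-8-one | C[C@@H]1[C@H]2C[C@H](C(C)(C)O)C(=O)CC(C)=C2CC13OCCO3
F3 | step 6 | (4R,5R,7S,8R)-3,3-ethylenedioxyguai-1(10)-ene-8,11-diol (8β-OH, cis) | C[C@@H]1[C@H]2C[C@H](C(C)(C)O)[C@H](O)CC(C)=C2CC13OCCO3
F4 | step 8 | 3,3-ethylenedioxyguaiane-8α,11-diol (H1 α, H5 β, H7 α, H10 α) | C[C@@H]1[C@H]2C[C@H](C(C)(C)O)[C@@H](O)C[C@H](C)[C@@H]2CC13OCCO3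
F5 | step 8 | 3,3-ethylenedioxy-11-hydroxyguaian-8β-yl methacrylate (H1 α, H10 α) | C[C@@H]1[C@H]2C[C@H](C(C)(C)O)[C@H](OC(=O)C(C)=C)C[C@H](C)[C@@H]2CC13OCCO3
F6 | step 8 | 11-acetoxy-3,3-ethylenedioxyguaian-8β-yl methacrylate (H1 α, H10 α) | C[C@@H]1[C@H]2C[C@H](C(C)(C)OC(C)=O)[C@H](OC(=O)C(C)=C)C[C@H](C)[C@@H]2CC13OCCO3
F7 | step 8 | 11-acetoxy-3-oxoguaian-8β-yl methacrylate (H1 α, H10 α) | C[C@@H]1[C@H]2C[C@H](C(C)(C)OC(C)=O)[C@H](OC(=O)C(C)=C)C[C@H](C)[C@@H]2CC1=O
F8 | step 8 | 1-epi-14, (1S,7S,8R,10S)-11-acetoxy-3-oxoguai-4-en-8-yl methacrylate | CC1=C2C[C@H](C(C)(C)OC(C)=O)[C@H](OC(=O)C(C)=C)C[C@H](C)[C@@H]2CC1=O
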